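Turn each run into one time: the substrate time τ, in which the enzyme brings substrate down by a factor e. We read it from the last substrate reading of a run:

c(substrate) = c(substrate, charged) · exp(−t/τ)

This is a pseudo-first-order reckoning, and we take τ as independent of the substrate charged.

| setting | north-east | south | south-east | Sunday's | Friday's | Tuesday's | Saturday's |
|---|---|---|---|---|---|---|---|
| substrate | 10 mM | 40 mM | 20 mM | 20 mM | 20 mM | 20 mM | 20 mM |
| free enzyme | 17 µM | 17 µM | 8.5 µM | 17 µM | 17 µM | 17 µM | 17 µM |
| temperature | −5 °C | 15 °C | −5 °C | 15 °C |  | 30 °C | 0 °C |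
| remark | run made earlier | run made earlier | run made earlier |  | at 30 °C until 10 min, from then on at 0 °C |  |  |
| time |  |  |  | 50 min | 50 min | 50 min | 50 min |

| run | time / min | target / % | substrate / % |
|---|---|---|---|
| north-east | 10.0 | 4 | 93 |
| north-east | 25.0 | 14 | 86 |
| north-east | 50.0 | 25 | 77 |
| north-east | 80.0 | 34 | 68 |
| north-east | 120 | 41 | 57 |
| south | 8.00 | 13 | 93 |
| south | 15.0 | 18 | 83 |
| south | 25.0 | 25 | 71 |
| south | 30.0 | 25 | 70 |
| south | 40.0 | 36 | 62 |
| south-east | 10.0 | 0 | 97 |
| south-east | 25.0 | 6 | 93 |
| south-east | 50.0 | 13 | 87 |
| south-east | 80.0 | 17 | 82 |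
| south-east | 120 | 21 | 76 |

(readings scatter by 2 percentage points)



1. the flask with the highest amount of target, in percent of the substrate charged ("all alike" if they lie within 1.5 percentage points) (Sunday's / Friday's / Tuesday's / Saturday's / all alike)
2. final target, as a percentage of the substrate charged, in Sunday's
3. final target, as a percentage of the substrate charged, in Friday's
4. final target, as a percentage of the substrate charged, in Tuesday's
5. final target, as a percentage of the substrate charged, in Saturday's

The north-east run gives 213 min at −5 °C and the south run 83.7 min at 15 °C, so that warming shortens τ by a factor 2.55. Taking ln τ as straight in temperature, and with 17 µM enzyme unless told otherwise, our ladder runs from fast to slow, each rung with the substrate we reckon left after 50 min: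

Tuesday's, 30 °C: τ = 41.5 min, left 30.0%

Sunday's, 15 °C: τ = 83.7 min, left 55.0%

Saturday's, 0 °C: the substrate time 169 min, left 74.4%

South-east run, 8.5 µM enzyme, −5 °C: τ = 437 min, twice the north-east value

Friday's spends 10 min on the Tuesday rung and the rest on the Saturday rung. The fractions of τ add, so we reckon 62.0% left.

At the last south reading, target and substrate add up to 98.0%, with a scatter of 2 percentage points on each reading. Reading the reacted substrate as target, we expect 45.0% in Sunday's, 38.0% in Friday's, 70.0% in Tuesday's and 25.6% in Saturday's. But Tuesday's stands hotter than any run read, so its balance is untested.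

The forecast gives 46%, 38%, 63% and 29% in that order and names Tuesday's. Its Tuesday figure is lower than ours, “trimmed for possible heat deactivation, which is untested”.

The flasks give, in the same order, 45.9%, 39.1%, 29.9% and 26.4%, and the most target stands in Sunday's.

    free enzyme → unfolded enzyme (k = 1.10 × 10⁻⁵ s⁻¹, Ea = 233 kJ mol⁻¹)
    2 free enzyme ⇌ resting dimer (K = 41000 M⁻¹, k = 130 M⁻¹ s⁻¹, Ea = 39.0 kJ mol⁻¹, ΔH = −14.0 kJ mol⁻¹)
    target → over-reaction product (k = 6.00 × 10⁻⁴ s⁻¹, Ea = 102 kJ mol⁻¹)
    substrate + free enzyme → target + free enzyme, rate k4*[substrate]*[free enzyme]/(1 + ([substrate]/Km4) + ([target]/Kp4)) (40.0 mM, 22.0 mM, k = 99.0 M⁻¹ s⁻¹, Ea = 42.0 kJ mol⁻¹)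
    (constants at 30 °C)

Tuesday's own substrate time, from its 14% left, is 25.9 min, and its target lives 27.8 min before passing into over-reaction product: the two are close, and at 50.0 min Tuesday's holds 55.7% over-reaction product beside 29.9% target. In Saturday's that passing is slower by a factor 85, which makes the life 2370 min, far longer than 169 min, and over-reaction product stands at 0.330%.

Now read Saturday's at 180 min. The same 169 min leaves 34.5% substrate, and that time is still far below 2370 min, so the reacted substrate should stay target. The computed flask holds 41.0% substrate, 56.3% target and 2.71% over-reaction product.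

Readings and results are simulated for substances that don't exist, and the scatter is random.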